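The O1–C2–C3 segment of the dihydrofuran ring B, with the isopropenyl group on C2 and the trans oxygen on C3, is treated as a ring-contracted 2,2-dimethylchroman-3,4-diol. Triflating the free hydroxyl of a trans-(3R,4S)-chroman-3-ol lets the ring oxygen expel the leaving group with inversion. The O–CMe2 bond then breaks and a methyl proton is lost, so a single operation creates the O1–C2 bond, ring B, the C2 stereocentre and the isopropenyl group. The precursor is an enantioenriched 6-acetylchroman with silyl ethers on the C7 phenol and the benzylic C4 oxygen, reached by Jacobsen epoxidation of the parent chromene. The Z side-chain acid is attached last.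

Key step: step 8

Assumption: the side-chain alkene is Z (methyl cis to the ester carbonyl), and the (R,R) salen–MnCl catalyst is taken to oxidise the chromene on the face leading to the (3R,4R) epoxide, as for other 2,2-dimethylchromenes.

Step 1
Reactants: 1 2,4-dihydroxyacetophenone
Product: 2 1-(2,4-dihydroxy-5-iodophenyl)ethanone
Conditions: ICl (1.0 equiv), AcOH, rt
Reagents that add atoms: iodine monochloride, ClI
Why: Electrophilic aromatic iodination under acidic, non-phenoxide conditions should go to C5, which is ortho to the free 4-hydroxyl, para to the chelated 2-hydroxyl and far less crowded than C3 between the two oxygens.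

Step 2
Reactants: 2 1-(2,4-dihydroxy-5-iodophenyl)ethanone; 3 2-methylbut-3-en-2-ol
Product: 4 (E)-1-[2,4-dihydroxy-5-(3-hydroxy-3-methylbut-1-en-1-yl)phenyl]ethanone
Conditions: Pd(OAc)2 (5 mol %), Et3N, DMF, 90 °C
Reagents that add atoms: none
Why: Mizoroki–Heck arylation of the terminal alkene by the aryl iodide should give the E styrenyl alcohol, because the tertiary carbinol carbon has no hydrogen for the alternative β-hydride elimination.

Step 3
Reactants: 4 (E)-1-[2,4-dihydroxy-5-(3-hydroxy-3-methylbut-1-en-1-yl)phenyl]ethanone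
Product: 6 1-(7-hydroxy-2,2-dimethyl-2H-chromen-6-yl)ethanone, via o-quinone methide 5 (not isolated)
Conditions: p-TsOH·H2O (cat.), toluene, 80 °C
Reagents that add atoms: none
Why: Acid-promoted loss of water from the tertiary allylic alcohol, assisted by the ortho and para hydroxyls, gives the vinylogous o-quinone methide 5, whose oxa-6π electrocyclisation (the usual cyclodehydration route to 2,2-dimethyl-2H-chromenes) can only engage the hydroxyl ortho to the side chain.

Step 4
Reactants: 6 1-(7-hydroxy-2,2-dimethyl-2H-chromen-6-yl)ethanone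
Product: 7 1-[7-(tert-butyldimethylsilyloxy)-2,2-dimethyl-2H-chromen-6-yl]ethanone
Conditions: TBSCl, imidazole, DMF, rt
Reagents that add atoms: tert-butyldimethylsilyl chloride, CC(C)(C)[Si](C)(C)Cl
Why: Standard silylation of the only hydroxyl keeps the phenol away from the oxo-manganese oxidant and from Tf2O later; TBSOTf is avoided because it would turn the methyl ketone into a silyl enol ether.

Step 5
Reactants: 7 1-[7-(tert-butyldimethylsilyloxy)-2,2-dimethyl-2H-chromen-6-yl]ethanone
Product: 8 (3R,4R)-6-acetyl-7-(tert-butyldimethylsilyloxy)-3,4-epoxy-2,2-dimethylchromane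
Conditions: (R,R)-[N,N'-bis(3,5-di-tert-butylsalicylidene)cyclohexane-1,2-diaminato]MnCl (5 mol %), mCPBA, NMO, CH2Cl2, −78 °C
Reagents that add atoms: mCPBA, OOC(=O)c1cccc(Cl)c1
Why: Jacobsen–Katsuki epoxidation, for which 2,2-dimethylchromenes are among the best substrates, should set both new stereocentres under catalyst control as the (3R,4R) epoxide; the anhydrous mCPBA/NMO protocol avoids the haloform and silyl-ether hydrolysis risks of alkaline bleach.

Step 6
Reactants: 8 (3R,4R)-6-acetyl-7-(tert-butyldimethylsilyloxy)-3,4-epoxy-2,2-dimethylchromane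
Product: 9 (3R,4S)-6-acetyl-7-(tert-butyldimethylsilyloxy)-2,2-dimethylchromane-3,4-diol
Conditions: HClO4 (cat.), THF/H2O, 0 °C
Reagents that add atoms: water, O
Why: Acid-catalysed epoxide hydrolysis in which water attacks the activated benzylic C4 (C3 is neopentyl-like) from the face opposite the epoxide oxygen, so C4 is inverted, C3 is untouched and the trans diol should result.

Step 7
Reactants: 9 (3R,4S)-6-acetyl-7-(tert-butyldimethylsilyloxy)-2,2-dimethylchromane-3,4-diol
Product: 10 (3R,4S)-6-acetyl-4,7-bis(tert-butyldimethylsilyloxy)-2,2-dimethylchroman-3-ol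
Conditions: TBSCl (1.2 equiv), imidazole, DMF, 0 °C → rt
Reagents that add atoms: tert-butyldimethylsilyl chloride, CC(C)(C)[Si](C)(C)Cl
Why: Regioselective silylation, since the benzylic C4 hydroxyl is an ordinary secondary alcohol whereas the C3 hydroxyl sits next to the quaternary C2 and should resist TBSCl/imidazole; neither stereocentre is touched.

Step 8
Reactants: 10 (3R,4S)-6-acetyl-4,7-bis(tert-butyldimethylsilyloxy)-2,2-dimethylchroman-3-ol
Product: 14 (2R,3S)-5-acetyl-3,6-bis(tert-butyldimethylsilyloxy)-2-isopropenyl-2,3-dihydrobenzofuran, via C3 triflate 11 (not isolated), via aryloxiranium ion 12 (not isolated), via tertiary cation 13 (not isolated)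
Conditions: Tf2O (1.1 equiv), 2,6-di-tert-butyl-4-methylpyridine (3 equiv), CH2Cl2, −78 °C → rt
Reagents that add atoms: none
Why: Tf2O converts the hindered C3 hydroxyl into triflate 11; in the half-chair with the C3 and C4 substituents pseudo-equatorial, the C3–OTf bond is antiperiplanar to the O1–C2 ring bond, so a lone pair on the aryl ether oxygen displaces triflate from the rear in a 3-exo-tet closure to give the bicyclic aryloxiranium ion 12. The O1–CMe2 bond of 12 then ionises, leaving the five-membered ring B (formed by contraction, O1 now bonded to the former chroman C3) and tertiary cation 13, and the hindered pyridine removes a methyl proton to give the isopropenyl group. The closest known reaction type is the dehydrative ring contraction of 2,2-dimethylchroman-3-ols to 2-isopropenyl-2,3-dihydrobenzofurans on activation of the hydroxyl, an anchimerically assisted displacement by an ether oxygen. The new C2 stereocentre is set by inversion at the triflate carbon (substrate control) while the silyloxy carbon is not touched, so the trans-(3R,4S) chromanol should give only the trans-(2R,3S) dihydrobenzofuran, with the absolute configuration inherited from the epoxidation. Oxygen participation must beat elimination, attack by the C4 oxygen and 1,2-shifts: C2 is quaternary and H4 is cis to the leaving group, so no antiperiplanar β-hydrogen exists, the bulky silyl ether is a poor neighbouring group where an ester would form an acyloxonium ion, and the gem-dimethyl carbon gives the oxiranium ion an easy tertiary-cation outlet. Tf2O is kept to about one equivalent at −78 °C because it triflates the alcohol much faster than it attacks the aryl ketone.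

Step 9
Reactants: 14 (2R,3S)-5-acetyl-3,6-bis(tert-butyldimethylsilyloxy)-2-isopropenyl-2,3-dihydrobenzofuran
Product: 15 (2R,3S)-5-acetyl-3,6-dihydroxy-2-isopropenyl-2,3-dihydrobenzofuran
Conditions: Bu4NF, AcOH (1:1), THF, 0 °C → rt
Reagents that add atoms: none
Why: Fluoride-mediated cleavage of both the aryl and the benzylic silyl ether; the acetic acid buffer keeps the C6 phenol protonated, which should suppress quinone-methide-type loss of the C3 oxygen and aromatisation to the benzofuran.

Step 10
Reactants: 16 but-2-ynoic acid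
Product: 17 tert-butyl but-2-ynoate
Conditions: isobutene, H2SO4 (cat.), CH2Cl2, sealed vessel, rt
Reagents that add atoms: isobutene, C=C(C)C
Why: Acid-catalysed addition of the carboxylic acid to isobutene gives a tert-butyl ester that resists 1,2-reduction in the next step and can later be cleaved without touching an acetate.

Step 11
Reactants: 17 tert-butyl but-2-ynoate
Product: 19 tert-butyl (Z)-2-(hydroxymethyl)but-2-enoate, via alkenylalane 18 (not isolated)
Conditions: i-Bu2AlH, HMPA, THF, 0 °C; then CH2O (gas), −78 °C → rt
Reagents that add atoms: formaldehyde, C=O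
Why: Conjugate hydroalumination of the ynoate by the i-Bu2AlH–HMPA complex is a syn addition (H to C3, Al to C2) giving alkenylalane 18, which should add to formaldehyde with retention (vinylalumination, an aluminium-mediated Baylis–Hillman-type hydroxymethylation), so the methyl group ends cis to the ester, the Z alkene.

Step 12
Reactants: 19 tert-butyl (Z)-2-(hydroxymethyl)but-2-enoate
Product: 20 tert-butyl (Z)-2-(acetoxymethyl)but-2-enoate
Conditions: Ac2O, pyridine, CH2Cl2, 0 °C → rt
Reagents that add atoms: acetic anhydride, CC(=O)OC(C)=O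
Why: Routine acetylation of the primary allylic alcohol, run without a nucleophilic catalyst such as DMAP because the product is an allylic acetate prone to SN2' attack.

Step 13
Reactants: 20 tert-butyl (Z)-2-(acetoxymethyl)but-2-enoate
Product: 21 (Z)-2-(acetoxymethyl)but-2-enoic acid
Conditions: TFA, CH2Cl2, 0 °C → rt
Reagents that add atoms: none
Why: Acidolysis of the tert-butyl ester (E1 loss of isobutene) should free the acid while leaving the primary acetate and the Z alkene unchanged.

Step 14
Reactants: 15 (2R,3S)-5-acetyl-3,6-dihydroxy-2-isopropenyl-2,3-dihydrobenzofuran; 21 (Z)-2-(acetoxymethyl)but-2-enoic acid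
Product: 23 (2R,3S)-5-acetyl-6-hydroxy-2-isopropenyl-2,3-dihydrobenzofuran-3-yl (Z)-2-(acetoxymethyl)but-2-enoate, via acid chloride 22 (not isolated)
Conditions: 21, 1-chloro-N,N,2-trimethylprop-1-en-1-amine, CH2Cl2, 0 °C → rt; then 15, 2,4,6-collidine, CH2Cl2, 0 °C → rt
Reagents that add atoms: none
Why: The acid chloride 22 is made under neutral conditions with the Ghosez reagent (no HCl, hence no Z to E isomerisation) and should acylate the secondary C3 alcohol rather than the C6 phenol, which is deactivated by its hydrogen bond to the acetyl group and is not deprotonated by the hindered, non-nucleophilic collidine; acylation occurs at oxygen, so both stereocentres are retained.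

Compound list
1 | 2,4-dihydroxyacetophenone | CC(=O)c1ccc(O)cc1O | starting material
2 | 1-(2,4-dihydroxy-5-iodophenyl)ethanone | CC(=O)c1cc(I)c(O)cc1O | intermediate
3 | 2-methylbut-3-en-2-ol | C=CC(C)(C)O | starting material
4 | (E)-1-[2,4-dihydroxy-5-(3-hydroxy-3-methylbut-1-en-1-yl)phenyl]ethanone | CC(=O)c1cc(/C=C/C(C)(C)O)c(O)cc1O | intermediate
5 | 4-acetyl-5-hydroxy-2-(3-methylbut-2-en-1-ylidene)cyclohexa-3,5-dien-1-one (o-quinone methide) | CC(=O)C1=CC(=CC=C(C)C)C(=O)C=C1O | intermediate (not isolated)
6 | 1-(7-hydroxy-2,2-dimethyl-2H-chromen-6-yl)ethanone | CC(=O)c1cc2C=CC(C)(C)Oc2cc1O | intermediate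
7 | 1-[7-(tert-butyldimethylsilyloxy)-2,2-dimethyl-2H-chromen-6-yl]ethanone | CC(=O)c1cc2C=CC(C)(C)Oc2cc1O[Si](C)(C)C(C)(C)C | intermediate
8 | (3R,4R)-6-acetyl-7-(tert-butyldimethylsilyloxy)-3,4-epoxy-2,2-dimethylchromane | CC1(C)Oc2cc(O[Si](C)(C)C(C)(C)C)c(C(C)=O)cc2[C@H]2O[C@@H]12 | intermediate
9 | (3R,4S)-6-acetyl-7-(tert-butyldimethylsilyloxy)-2,2-dimethylchromane-3,4-diol | CC1(C)Oc2cc(O[Si](C)(C)C(C)(C)C)c(C(C)=O)cc2[C@H](O)[C@H]1O | intermediate
10 | (3R,4S)-6-acetyl-4,7-bis(tert-butyldimethylsilyloxy)-2,2-dimethylchroman-3-ol | CC1(C)Oc2cc(O[Si](C)(C)C(C)(C)C)c(C(C)=O)cc2[C@H](O[Si](C)(C)C(C)(C)C)[C@H]1O | intermediate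
11 | (3R,4S)-6-acetyl-4,7-bis(tert-butyldimethylsilyloxy)-2,2-dimethylchroman-3-yl trifluoromethanesulfonate | CC1(C)Oc2cc(O[Si](C)(C)C(C)(C)C)c(C(C)=O)cc2[C@H](O[Si](C)(C)C(C)(C)C)[C@H]1OS(=O)(=O)C(F)(F)F | intermediate (not isolated)
12 | bicyclic aryloxiranium ion (O1 bonded to the aryl carbon, CMe2 and the former C3) | CC1(C)[O+]2c3cc(O[Si](C)(C)C(C)(C)C)c(C(C)=O)cc3[C@H](O[Si](C)(C)C(C)(C)C)[C@@H]12 | intermediate (not isolated)
13 | 2-[(2R,3S)-5-acetyl-3,6-bis(tert-butyldimethylsilyloxy)-2,3-dihydrobenzofuran-2-yl]propan-2-ylium | C[C+](C)[C@H]1Oc2cc(O[Si](C)(C)C(C)(C)C)c(C(C)=O)cc2[C@@H]1O[Si](C)(C)C(C)(C)C | intermediate (not isolated)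
14 | (2R,3S)-5-acetyl-3,6-bis(tert-butyldimethylsilyloxy)-2-isopropenyl-2,3-dihydrobenzofuran | C=C(C)[C@H]1Oc2cc(O[Si](C)(C)C(C)(C)C)c(C(C)=O)cc2[C@@H]1O[Si](C)(C)C(C)(C)C | intermediate
15 | (2R,3S)-5-acetyl-3,6-dihydroxy-2-isopropenyl-2,3-dihydrobenzofuran | C=C(C)[C@H]1Oc2cc(O)c(C(C)=O)cc2[C@@H]1O | intermediate
16 | but-2-ynoic acid | CC#CC(O)=O | starting material
17 | tert-butyl but-2-ynoate | CC#CC(=O)OC(C)(C)C | intermediate
18 | tert-butyl (E)-2-(diisobutylalumanyl)but-2-enoate | CC(C)(C)OC(=O)/C(=C\C)[Al](CC(C)C)CC(C)C | intermediate (not isolated)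
19 | tert-butyl (Z)-2-(hydroxymethyl)but-2-enoate | CC(C)(C)OC(=O)/C(=C\C)CO | intermediate
20 | tert-butyl (Z)-2-(acetoxymethyl)but-2-enoate | CC(C)(C)OC(=O)/C(=C\C)COC(C)=O | intermediate
21 | (Z)-2-(acetoxymethyl)but-2-enoic acid | OC(=O)/C(=C\C)COC(C)=O | intermediate
22 | (Z)-2-(acetoxymethyl)but-2-enoyl chloride | ClC(=O)/C(=C\C)COC(C)=O | intermediate (not isolated)
23 | (2R,3S)-5-acetyl-6-hydroxy-2-isopropenyl-2,3-dihydrobenzofuran-3-yl (Z)-2-(acetoxymethyl)but-2-enoate | C=C(C)[C@H]1Oc2cc(O)c(C(C)=O)cc2[C@@H]1OC(=O)/C(=C\C)COC(C)=O | target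

Total step count: 14. Longest linear sequence: 10 steps (steps 1–9 and 14, from 1 to 23); the side-chain acid takes steps 10–13.

Steps most likely to fail

Step 8. The ionising triflate may be diverted: the C4–aryl bond is also antiperiplanar to the leaving group and is pushed by the silyloxy oxygen, so it can migrate (semipinacol-type contraction). The electron-rich acetyl oxygen can also be triflated, or the cation can lose the wrong proton. The fallback sets out from 10 and separates ionisation from alkene formation with a milder leaving group. Mesylation (MsCl, Et3N, CH2Cl2, 0 °C) should give (3R,4S)-6-acetyl-4,7-bis(tert-butyldimethylsilyloxy)-2,2-dimethylchroman-3-yl methanesulfonate F1, which ionises only with anchimeric help. Buffered solvolysis (2,6-lutidine, aqueous 2,2,2-trifluoroethanol, 60 °C) should pass through the same oxiranium ion and let water capture the tertiary centre, giving (2S,3S)-5-acetyl-3,6-bis(tert-butyldimethylsilyloxy)-2-(2-hydroxypropan-2-yl)-2,3-dihydrobenzofuran F2. Dehydration of this tertiary alcohol with SOCl2/pyridine at 0 °C should then give 14, where the route is rejoined.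

Step 11. Alkene geometry may be lost if the α-aluminio enoate equilibrates through an aluminium allenolate before the C–C bond forms, and capture of gaseous formaldehyde may be inefficient. The fallback sets out from 17 and builds the same alkene by three stereoretentive operations. Syn hydrostannation (Bu3SnH, Pd(PPh3)4 cat., THF, 0 °C → rt) should place tin at C2 and give tert-butyl (E)-2-(tributylstannyl)but-2-enoate F3. Iododestannylation (I2, CH2Cl2, 0 °C) should give tert-butyl (E)-2-iodobut-2-enoate F4 with retention. Stille hydroxymethylation with Bu3SnCH2OH (Pd(PPh3)4, dioxane, 80 °C) should then give 19, where the route is rejoined.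

Step 6. The epoxide may open through an open benzylic cation with partial front-side capture by water, which erodes the trans relationship at C4. The fallback sets out from 9 obtained as a mixture of C4 epimers and makes the sequence stereoconvergent. Selective oxidation of the benzylic alcohol (MnO2, CH2Cl2, rt) should give (3S)-6-acetyl-7-(tert-butyldimethylsilyloxy)-3-hydroxy-2,2-dimethylchroman-4-one F5 from both epimers. Hydroxyl-directed reduction (Me4NBH(OAc)3, MeCN/AcOH, −20 °C) delivers hydride to C4 from the face of the C3 oxygen and should return the pure trans diol 9, where the route is rejoined.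

Further compounds
F1 | step 8 | (3R,4S)-6-acetyl-4,7-bis(tert-butyldimethylsilyloxy)-2,2-dimethylchroman-3-yl methanesulfonate | CC1(C)Oc2cc(O[Si](C)(C)C(C)(C)C)c(C(C)=O)cc2[C@H](O[Si](C)(C)C(C)(C)C)[C@H]1OS(C)(=O)=O
F2 | step 8 | (2S,3S)-5-acetyl-3,6-bis(tert-butyldimethylsilyloxy)-2-(2-hydroxypropan-2-yl)-2,3-dihydrobenzofuran | CC(C)(O)[C@H]1Oc2cc(O[Si](C)(C)C(C)(C)C)c(C(C)=O)cc2[C@@H]1O[Si](C)(C)C(C)(C)C
F3 | step 11 | tert-butyl (E)-2-(tributylstannyl)but-2-enoate | CC(C)(C)OC(=O)/C(=C\C)[Sn](CCCC)(CCCC)CCCC
F4 | step 11 | tert-butyl (E)-2-iodobut-2-enoate | CC(C)(C)OC(=O)/C(I)=C\C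
F5 | step 6 | (3S)-6-acetyl-7-(tert-butyldimethylsilyloxy)-3-hydroxy-2,2-dimethylchroman-4-one | CC1(C)Oc2cc(O[Si](C)(C)C(C)(C)C)c(C(C)=O)cc2C(=O)[C@H]1O
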